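**Retrosynthetic overview**
- Ring C is disconnected last by a Diels–Alder cut (C12–C1' and C15–C6') into a (12E)-labda-8(17),12,14-triene and the C5' dimethyl monoketal of a 2-(chromon-2-yl)quinone; ketal hydrolysis then frees the C5' ketone of ring D.
- The diene comes from the C12 ester by reduction to the aldehyde and two Wittig steps; the C7 oxygen is placed earlier by allylic oxidation of the 8(17)-ene.
- The route rests on the tertiary C9 carbinol bonded to C8, which carries the exocyclic C17 methylene, in ring B: the C8–C9 bond is cut to an 8,9-seco β-keto ester alkyne made from (+)-sclareolide.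
- The dienophile comes from a chalcone, closed to the flavone and dearomatised in its 2'-hydroxy-4',5'-dimethoxyphenyl ring.
- Ring order: ring A (from sclareolide), ring B (step 4), chromone (step 13), ring D as dienone (step 15), ring C (step 16).

Key step: step 4

Remark: locants are labdane C1–C20 for the terpenoid (C17 on C8, C20 on C10), C1'–C6' for ring D and double primes for the chromone; 2-hydroxy-4,5-dimethoxybenzaldehyde is taken as commercial; the target's relative configuration (C11, the chromone and H-6' on one face of ring C) is that of a cycloadduct of the 12E diene formed with the chromone, not ring D, in the endo position, and the ketal is chosen to favour that mode.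

Step 1
Reactants: 1 (+)-sclareolide
Product: 2 methyl 13,14,15,16-tetranorlabd-8-en-12-oate (Δ8(9) ester; 5α-H, 10β-CH3)
Conditions: H2SO4 (conc., 0.5 equiv), MeOH, reflux; minor Δ7 and Δ8(17) isomers removed on AgNO3-impregnated silica
Reagents that add atoms: methanol, CO
Why: Acid-catalysed lactone opening through the tertiary C8 cation with Fischer esterification, the proton being lost from C9 to give the tetrasubstituted Δ8(9) alkene as the thermodynamic isomer, while C5 and C10 are not touched.

Step 2
Reactants: 2 methyl 13,14,15,16-tetranorlabd-8-en-12-oate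
Product: 3 methyl 8,9-dioxo-8,9-seco-13,14,15,16-tetranorlabdan-12-oate (diketo ester; 5α-H, 10β-CH3)
Conditions: O3, CH2Cl2–MeOH, −78 °C; then Me2S, −78 °C → rt
Reagents that add atoms: ozone, [O-][O+]=O
Why: Ozonolysis with reductive work-up cleaves the electron-rich tetrasubstituted C8=C9 bond to the C8 methyl ketone and the C9 ketone of a β-keto ester, and no stereocentre is formed or lost.

Step 3
Reactants: 3 methyl 8,9-dioxo-8,9-seco-13,14,15,16-tetranorlabdan-12-oate
Product: 5 methyl 9-oxo-8,9-seco-13,14,15,16-tetranorlabd-8(17)-yn-12-oate (8,9-seco β-keto ester alkyne), via enol phosphate 4 (not isolated)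
Conditions: LiN(i-Pr)2 (2.1 equiv), THF, −78 °C; ClP(O)(OEt)2 (1.05 equiv), −78 °C; LiN(i-Pr)2 (2.5 equiv), −78 °C → rt; aq NH4Cl
Reagents that add atoms: none
Why: Alkyne synthesis from a methyl ketone by enol phosphate elimination: the first equivalent of amide base stores the β-keto ester as its enolate (C10 is quaternary, so nothing more can be removed on that side), the second takes a C17 proton under kinetic control, the more reactive ketone enolate is O-phosphorylated and excess base eliminates the phosphate to the C8≡C17 alkyne.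

Step 4
Reactants: 5 methyl 9-oxo-8,9-seco-13,14,15,16-tetranorlabd-8(17)-yn-12-oate
Product: 6 methyl 9α-hydroxy-13,14,15,16-tetranorlabd-8(17)-en-12-oate (5α-H, 10β-CH3)
Conditions: SmI2 (divalent samarium, 3 equiv), HMPA (10 equiv), t-BuOH (2 equiv), THF, −20 °C → rt
Reagents that add atoms: none
Why: SmI2, made more reducing by HMPA, gives one electron to the C9 ketone, which sits in a chelate with the ester carbonyl, and the ketyl adds to C8 of the terminal alkyne; the vinyl radical at C17 is reduced by a second SmI2 and protonated by tert-butanol. The closest known reaction type is the SmI2-promoted reductive ketyl–alkyne (and ketyl–alkene) cyclisation of β-keto esters. Ring B closes as a six-membered carbocycle in the 6-exo-dig mode, trans-fused because the two arms are already equatorial on C5 and C10 of the ring A chair. The new stereocentre C9 is set in a chair transition state with the larger CH2CO2Me arm equatorial and the samarium-bound oxygen axial, anti to the axial C10 methyl, which gives the 9α-hydroxyl. The step needs cyclisation to outrun reduction of the ketone to the secondary alcohol and pinacol coupling: the gauche placement of the two arms, the quaternary C10 and HMPA secure this, and the ester and the alkyne C–H are not touched.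

Step 5
Reactants: 6 methyl 9α-hydroxy-13,14,15,16-tetranorlabd-8(17)-en-12-oate
Product: 7 methyl 9α-(triethylsilyloxy)-13,14,15,16-tetranorlabd-8(17)-en-12-oate
Conditions: Et3SiOTf, 2,6-lutidine, CH2Cl2, −78 → 0 °C
Reagents that add atoms: triethylsilyl trifluoromethanesulfonate, CC[Si](CC)(CC)OS(=O)(=O)C(F)(F)F
Why: Silyl ether formation with a silyl triflate, which is reactive enough for the hindered tertiary C9 hydroxyl, blocks retro-aldol and β-elimination pathways in the aldehyde chemistry that follows, and 2,6-lutidine does not enolise the ester.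

Step 6
Reactants: 7 methyl 9α-(triethylsilyloxy)-13,14,15,16-tetranorlabd-8(17)-en-12-oate
Product: 8 methyl 7α-hydroxy-9α-(triethylsilyloxy)-13,14,15,16-tetranorlabd-8(17)-en-12-oate
Conditions: SeO2 (0.3 equiv), t-BuOOH (3 equiv), CH2Cl2, rt
Reagents that add atoms: tert-butyl hydroperoxide, CC(C)(C)OO (terminal oxidant); selenium dioxide, O=[Se]=O (oxygen carrier, catalytic)
Why: Allylic oxidation with SeO2 (ene reaction at C17, then a [2,3]-sigmatropic shift) can take a hydrogen only from C7 because C9 is fully substituted, and returns the oxygen to the axial α face of C7, a centre that step 17 turns into the ketone.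

Step 7
Reactants: 8 methyl 7α-hydroxy-9α-(triethylsilyloxy)-13,14,15,16-tetranorlabd-8(17)-en-12-oate
Product: 9 7α-hydroxy-9α-(triethylsilyloxy)-13,14,15,16-tetranorlabd-8(17)-en-12-al
Conditions: i-Bu2AlH (2.2 equiv), CH2Cl2, −78 °C; MeOH, then aq potassium sodium tartrate (KNaC4H4O6)
Reagents that add atoms: none
Why: Partial ester reduction with i-Bu2AlH at low temperature stops at the aluminium hemiacetal, which collapses to the aldehyde only on work-up, one extra equivalent of hydride being spent on the C7 hydroxyl.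

Step 8
Reactants: 9 7α-hydroxy-9α-(triethylsilyloxy)-13,14,15,16-tetranorlabd-8(17)-en-12-al
Product: 10 (12E)-7α-hydroxy-9α-(triethylsilyloxy)-15-norlabda-8(17),12-dien-14-al
Conditions: Ph3P=C(CH3)CHO (1.3 equiv), toluene, 90 °C
Reagents that add atoms: 2-(triphenylphosphoranylidene)propanal, CC(C=O)=P(c1ccccc1)(c1ccccc1)c1ccccc1
Why: Wittig olefination with a formyl-stabilised ylide gives the E enal (C11 and the C16 methyl cis) and stops there because the conjugated aldehyde formed is much less reactive towards this ylide than the saturated one.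

Step 9
Reactants: 10 (12E)-7α-hydroxy-9α-(triethylsilyloxy)-15-norlabda-8(17),12-dien-14-al
Product: 11 (12E)-9α-(triethylsilyloxy)labda-8(17),12,14-trien-7α-ol
Conditions: Ph3PCH3Br (3 equiv), KN(SiMe3)2 (2.9 equiv), THF, 0 °C; then 10, −78 → 0 °C
Reagents that add atoms: methyltriphenylphosphonium bromide, C[P+](c1ccccc1)(c1ccccc1)c1ccccc1.[Br-]
Why: Wittig methylenation converts the enal carbonyl into the C14=C15 vinyl group without touching the C12=C13 geometry, the excess ylide covering the free C7 hydroxyl.

Step 10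
Reactants: 12 2',4',6'-trihydroxyacetophenone
Product: 13 1-[2,4-bis(benzyloxy)-6-hydroxyphenyl]ethanone
Conditions: BnBr (2.05 equiv), K2CO3 (2.2 equiv), DMF, rt
Reagents that add atoms: benzyl bromide, BrCc1ccccc1
Why: Williamson ether synthesis in which the hydroxyl hydrogen-bonded to the acetyl carbonyl is the least nucleophilic, so the two benzyl groups go to the para and to one ortho oxygen.

Step 11
Reactants: 14 2-hydroxy-4,5-dimethoxybenzaldehyde
Product: 15 2-(benzyloxy)-4,5-dimethoxybenzaldehyde
Conditions: BnBr, K2CO3, DMF, 60 °C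
Reagents that add atoms: benzyl bromide, BrCc1ccccc1
Why: Williamson ether synthesis protects the phenol as a benzyl ether that is later removed together with those of the other ring.

Step 12
Reactants: 13 1-[2,4-bis(benzyloxy)-6-hydroxyphenyl]ethanone; 15 2-(benzyloxy)-4,5-dimethoxybenzaldehyde
Product: 16 (E)-1-[2,4-bis(benzyloxy)-6-hydroxyphenyl]-3-[2-(benzyloxy)-4,5-dimethoxyphenyl]prop-2-en-1-one
Conditions: KOH (50% aq), EtOH, rt
Reagents that add atoms: none
Why: Claisen–Schmidt condensation of the acetophenone enolate with the non-enolisable aldehyde, with loss of water, gives the E chalcone.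

Step 13
Reactants: 16 (E)-1-[2,4-bis(benzyloxy)-6-hydroxyphenyl]-3-[2-(benzyloxy)-4,5-dimethoxyphenyl]prop-2-en-1-one
Product: 18 5,7-bis(benzyloxy)-2-[2-(benzyloxy)-4,5-dimethoxyphenyl]-4H-chromen-4-one, via flavanone 17 (not isolated)
Conditions: I2 (0.1 equiv), DMSO, 130 °C
Reagents that add atoms: none
Why: Iodine-catalysed oxidative cyclisation in which oxa-Michael addition of the free phenol gives the flavanone, which is dehydrogenated by iodination and loss of HI, DMSO returning HI to I2.

Step 14
Reactants: 18 5,7-bis(benzyloxy)-2-[2-(benzyloxy)-4,5-dimethoxyphenyl]-4H-chromen-4-one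
Product: 19 5,7-dihydroxy-2-(2-hydroxy-4,5-dimethoxyphenyl)-4H-chromen-4-one
Conditions: H2 (1 atm), 10% Pd/C, THF–MeOH, rt
Reagents that add atoms: none
Why: Hydrogenolysis of the three benzyl ethers over Pd, the C2''=C3'' bond of the chromone being part of a vinylogous ester that is not hydrogenated at one atmosphere.

Step 15
Reactants: 19 5,7-dihydroxy-2-(2-hydroxy-4,5-dimethoxyphenyl)-4H-chromen-4-one
Product: 20 2-(5,7-dihydroxy-4-oxo-4H-chromen-2-yl)-4,4,5-trimethoxycyclohexa-2,5-dien-1-one (ring D dienone: C2' ketone, 4'-OMe, C5' dimethyl ketal)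
Conditions: PhI(OAc)2 (1.05 equiv), MeOH, 0 °C
Reagents that add atoms: methanol, CO
Why: Oxidative dearomatisation of a para-methoxyphenol by PhI(OAc)2 with capture of methanol at C5' gives the quinone monoketal, the electron-rich ring that carries the 2'-hydroxyl being oxidised in preference to the 5,7-dihydroxy ring, which is deactivated by the chromone carbonyl.

Step 16
Reactants: 11 (12E)-9α-(triethylsilyloxy)labda-8(17),12,14-trien-7α-ol; 20 2-(5,7-dihydroxy-4-oxo-4H-chromen-2-yl)-4,4,5-trimethoxycyclohexa-2,5-dien-1-one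
Product: 21 cycloadduct with ring C (C12, C13=C14, C15, C6', C1') cis-fused to ring D (C2' ketone, C3'=C4' with 4'-OMe, C5' dimethyl ketal), 5,7-dihydroxychromon-2-yl on C1', and C11, the chromone and H-6' on one face of ring C; terpenoid part 7α-OH, 9α-OSiEt3, 8(17)-ene
Conditions: 20 (1.5 equiv), BHT (0.05 equiv), 1,4-dioxane, 100 °C, sealed tube; chromatography
Reagents that add atoms: none
Why: Thermal Diels–Alder reaction in which the unsubstituted terminus C15 bonds to C6', the β-carbon of the only ring D enone, and C12 to C1' (the ortho orientation of a 1-substituted diene), suprafacial addition to the C1'=C6' bond gives the cis ring fusion, the methoxy groups of the C5' ketal block the approach with ring D under the diene so that the chromone takes the endo position and the E substituent C11 ends up cis to the chromone and to H-6', and the choice between the two enantiofaces of 20 is only weakly biased by the remote C9 centre, so the diastereomer from the other face is expected as a by-product to be removed by chromatography.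

Step 17
Reactants: 21 cycloadduct (7α-OH, 9α-OSiEt3, C5' dimethyl ketal)
Product: 22 7-oxo cycloadduct (8(17)-en-7-one, 9α-OSiEt3, C5' dimethyl ketal; ring C and ring D as in 21)
Conditions: MnO2 (activated, 20 equiv), EtOAc, rt
Reagents that add atoms: none
Why: Allylic alcohol oxidation with MnO2 gives the exo-methylene ketone and spares the phenols, the silyl ether and the alkenes, and it removes the C7 stereocentre.

Step 18
Reactants: 22 7-oxo cycloadduct (9α-OSiEt3, C5' dimethyl ketal)
Product: 23 CNP0241859.1 (target)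
Conditions: HF (48% aq), MeCN, 0 °C → rt; pH 7 phosphate buffer
Reagents that add atoms: water, O
Why: Acid-catalysed ketal hydrolysis frees the C5' ketone while the 4'-methoxy enone, a vinylogous ester, survives, and HF cleaves the silyl ether; no base is present, so the C6' hydrogen next to the new ketone keeps the cis ring fusion.

**Compound list**
1 | (+)-sclareolide | C[C@@]12CC[C@H]3C(C)(C)CCC[C@]3(C)[C@H]1CC(=O)O2 | starting material
2 | methyl 13,14,15,16-tetranorlabd-8-en-12-oate (5α-H, 10β-CH3) | COC(=O)CC1=C(C)CC[C@H]2C(C)(C)CCC[C@]12C | intermediate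
3 | methyl 8,9-dioxo-8,9-seco-13,14,15,16-tetranorlabdan-12-oate | CC(=O)CC[C@H]1C(C)(C)CCC[C@]1(C)C(=O)CC(=O)OC | intermediate
4 | C8 enol diethyl phosphate of 3 (C8=C17), β-keto ester in neutral form | C=C(OP(=O)(OCC)OCC)CC[C@H]1C(C)(C)CCC[C@]1(C)C(=O)CC(=O)OC | intermediate (not isolated)
5 | methyl 9-oxo-8,9-seco-13,14,15,16-tetranorlabd-8(17)-yn-12-oate | C#CCC[C@H]1C(C)(C)CCC[C@]1(C)C(=O)CC(=O)OC | intermediate
6 | methyl 9α-hydroxy-13,14,15,16-tetranorlabd-8(17)-en-12-oate | C=C1CC[C@H]2C(C)(C)CCC[C@]2(C)[C@@]1(O)CC(=O)OC | intermediate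
7 | methyl 9α-(triethylsilyloxy)-13,14,15,16-tetranorlabd-8(17)-en-12-oate | C=C1CC[C@H]2C(C)(C)CCC[C@]2(C)[C@@]1(O[Si](CC)(CC)CC)CC(=O)OC | intermediate
8 | methyl 7α-hydroxy-9α-(triethylsilyloxy)-13,14,15,16-tetranorlabd-8(17)-en-12-oate | C=C1[C@H](O)C[C@H]2C(C)(C)CCC[C@]2(C)[C@@]1(O[Si](CC)(CC)CC)CC(=O)OC | intermediate
9 | 7α-hydroxy-9α-(triethylsilyloxy)-13,14,15,16-tetranorlabd-8(17)-en-12-al | C=C1[C@H](O)C[C@H]2C(C)(C)CCC[C@]2(C)[C@@]1(O[Si](CC)(CC)CC)CC=O | intermediate
10 | (12E)-7α-hydroxy-9α-(triethylsilyloxy)-15-norlabda-8(17),12-dien-14-al | C=C1[C@H](O)C[C@H]2C(C)(C)CCC[C@]2(C)[C@@]1(O[Si](CC)(CC)CC)C/C=C(\C)C=O | intermediate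
11 | (12E)-9α-(triethylsilyloxy)labda-8(17),12,14-trien-7α-ol | C=C1[C@H](O)C[C@H]2C(C)(C)CCC[C@]2(C)[C@@]1(O[Si](CC)(CC)CC)C/C=C(\C)C=C | intermediate
12 | 2',4',6'-trihydroxyacetophenone | CC(=O)c1c(O)cc(O)cc1O | starting material
13 | 1-[2,4-bis(benzyloxy)-6-hydroxyphenyl]ethanone | CC(=O)c1c(O)cc(OCc2ccccc2)cc1OCc1ccccc1 | intermediate
14 | 2-hydroxy-4,5-dimethoxybenzaldehyde | O=Cc1cc(OC)c(OC)cc1O | starting material
15 | 2-(benzyloxy)-4,5-dimethoxybenzaldehyde | O=Cc1cc(OC)c(OC)cc1OCc1ccccc1 | intermediate
16 | (E)-1-[2,4-bis(benzyloxy)-6-hydroxyphenyl]-3-[2-(benzyloxy)-4,5-dimethoxyphenyl]prop-2-en-1-one | O=C(/C=C/c1cc(OC)c(OC)cc1OCc1ccccc1)c1c(O)cc(OCc2ccccc2)cc1OCc1ccccc1 | intermediate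
17 | racemic 5,7-bis(benzyloxy)-2-[2-(benzyloxy)-4,5-dimethoxyphenyl]chroman-4-one | O=C1CC(c2cc(OC)c(OC)cc2OCc2ccccc2)Oc2cc(OCc3ccccc3)cc(OCc3ccccc3)c21 | intermediate (not isolated)
18 | 5,7-bis(benzyloxy)-2-[2-(benzyloxy)-4,5-dimethoxyphenyl]-4H-chromen-4-one | O=c1cc(-c2cc(OC)c(OC)cc2OCc2ccccc2)oc2cc(OCc3ccccc3)cc(OCc3ccccc3)c12 | intermediate
19 | 5,7-dihydroxy-2-(2-hydroxy-4,5-dimethoxyphenyl)-4H-chromen-4-one | O=c1cc(-c2cc(OC)c(OC)cc2O)oc2cc(O)cc(O)c12 | intermediate
20 | 2-(5,7-dihydroxy-4-oxo-4H-chromen-2-yl)-4,4,5-trimethoxycyclohexa-2,5-dien-1-one | O=C1C=C(OC)C(OC)(OC)C=C1c1cc(=O)c2c(O)cc(O)cc2o1 | intermediate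
21 | cycloadduct: 7α-hydroxy, 9α-triethylsilyloxy, 8(17)-ene; ring C cis-fused to ring D with C5' dimethyl ketal; C11, chromone and H-6' cis on ring C | C=C1[C@H](O)C[C@H]2C(C)(C)CCC[C@]2(C)[C@@]1(O[Si](CC)(CC)CC)C[C@@H]1C(C)=CC[C@H]2C(OC)(OC)C(OC)=CC(=O)[C@@]12c1cc(=O)c2c(O)cc(O)cc2o1 | intermediate
22 | 7-oxo cycloadduct: 8(17)-en-7-one, 9α-triethylsilyloxy, C5' dimethyl ketal | C=C1C(=O)C[C@H]2C(C)(C)CCC[C@]2(C)[C@@]1(O[Si](CC)(CC)CC)C[C@@H]1C(C)=CC[C@H]2C(OC)(OC)C(OC)=CC(=O)[C@@]12c1cc(=O)c2c(O)cc(O)cc2o1 | intermediate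
23 | CNP0241859.1 | C=C1C(=O)C[C@H]2C(C)(C)CCC[C@]2(C)[C@@]1(O)C[C@@H]1C(C)=CC[C@H]2C(=O)C(OC)=CC(=O)[C@@]12c1cc(=O)c2c(O)cc(O)cc2o1 | target

**Totals**
Total step count: 18. Longest linear sequence: 12 steps (steps 1–9 and 16–18, from (+)-sclareolide).

**Steps most likely to fail**

1. Step 16 (cycloaddition). The addition at the hindered C6' may be slow enough for the ketal to decay on long heating. The dienophile may approach with ring D under the diene, which gives the C12-epimeric series. Both enantiofaces of 20 may react, because C9 is too far away to choose between them. Fallback, auxiliary control in place of substrate control: setting out from 20, ketal exchange with (1S,2S)-1,2-diphenylethane-1,2-diol (PPTS, benzene, 4 Å sieves, 50 °C) should give the C2-symmetric spiro dioxolane F1. In F1 a phenyl group lies over C6' on the face that leads to the unwanted series. Cycloaddition with 11 under the conditions of step 16 should give the adduct F2, and MnO2 the C7 ketone F3. Aqueous CF3CO2H, then HF in MeCN, releases the diol and the silyl group, and the fallback comes back to the route at 23.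

2. Step 4 (key step). The ketyl may be reduced to the secondary alcohol before it reaches the alkyne, or the ring may close through the chair with the ester arm axial (C9 epimer). Fallback, polar in place of radical closure of the same C8–C9 bond: setting out from 5, Markovnikov hydroiodination (NaI, Me3SiCl, H2O, MeCN) should give the 2-iodoalkene F4. An intramolecular Nozaki–Hiyama–Kishi reaction (CrCl2, divalent chromium, with catalytic NiCl2, DMF) then adds the C8 vinylchromium to the chelated C9 ketone and comes back at 6.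

3. Step 3 (alkyne formation). A proton may be removed at C7 instead of C17, or the stored β-keto ester enolate may be phosphorylated, which leads to allene and mixed phosphate products. Fallback, covalent masking in place of storage as an enolate: setting out from 3, NaH (1 equiv) and t-BuMe2SiCl should silylate only the β-keto ester, as the Z silyl enol ether F5. LiN(i-Pr)2 and ClP(O)(OEt)2 then give the enol phosphate F6, and more LiN(i-Pr)2 the alkyne F7. HF·pyridine cleaves the enol ether and comes back at 5.

**Further compounds**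
F1 | step 16 | 2-(5,7-dihydroxy-4-oxo-4H-chromen-2-yl)-5-methoxycyclohexa-2,5-dien-1-one 4-spiro-(4S,5S)-4,5-diphenyl-1,3-dioxolane | O=C1C=C(OC)C2(O[C@@H](c3ccccc3)[C@H](c3ccccc3)O2)C=C1c1cc(=O)c2c(O)cc(O)cc2o1
F2 | step 16 | cycloadduct as 21 with the C5' (4S,5S)-4,5-diphenyl-1,3-dioxolane ketal | C=C1[C@H](O)C[C@H]2C(C)(C)CCC[C@]2(C)[C@@]1(O[Si](CC)(CC)CC)C[C@@H]1C(C)=CC[C@H]2C3(O[C@@H](c4ccccc4)[C@H](c4ccccc4)O3)C(OC)=CC(=O)[C@@]12c1cc(=O)c2c(O)cc(O)cc2o1
F3 | step 16 | 7-oxo cycloadduct as 22 with the C5' (4S,5S)-4,5-diphenyl-1,3-dioxolane ketal | C=C1C(=O)C[C@H]2C(C)(C)CCC[C@]2(C)[C@@]1(O[Si](CC)(CC)CC)C[C@@H]1C(C)=CC[C@H]2C3(O[C@@H](c4ccccc4)[C@H](c4ccccc4)O3)C(OC)=CC(=O)[C@@]12c1cc(=O)c2c(O)cc(O)cc2o1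
F4 | step 4 | methyl 8-iodo-9-oxo-8,9-seco-13,14,15,16-tetranorlabd-8(17)-en-12-oate | C=C(I)CC[C@H]1C(C)(C)CCC[C@]1(C)C(=O)CC(=O)OC
F5 | step 3 | (Z)-9-O-tert-butyldimethylsilyl enol ether of 3 (C9=C11) | CC(=O)CC[C@H]1C(C)(C)CCC[C@]1(C)/C(O[Si](C)(C)C(C)(C)C)=C/C(=O)OC
F6 | step 3 | C8 enol diethyl phosphate of F5 | C=C(OP(=O)(OCC)OCC)CC[C@H]1C(C)(C)CCC[C@]1(C)/C(O[Si](C)(C)C(C)(C)C)=C/C(=O)OC
F7 | step 3 | (Z)-9-O-tert-butyldimethylsilyl enol ether of 5 | C#CCC[C@H]1C(C)(C)CCC[C@]1(C)/C(O[Si](C)(C)C(C)(C)C)=C/C(=O)OC
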